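A charge of 5.0 µM of free enzyme has to carry 10 mM of starting material, and the decision for the next run is whether birch's 12.0 mM of scavenger can replace elm's 24.0 mM, and whether 40 h is long enough.

- elm: starting material 10 mM; second substrate 11.0 mM; scavenger 24.0 mM; free enzyme 5.0 µM; time 40 h
- birch: starting material 10 mM; second substrate 11.0 mM; scavenger 12.0 mM; free enzyme 5.0 µM; time 40 h

    starting material + free enzyme ⇌ first complex (K1 = 150 M⁻¹, k1 = 53 M⁻¹ s⁻¹)
    second complex → free enzyme + target (k2 = 0.094 s⁻¹)
    first complex → loaded enzyme + first product (k3 = 0.10 s⁻¹)
    scavenger + first product → scavenged by-product (k4 = 0.10 M⁻¹ s⁻¹)
    second substrate + loaded enzyme ⇌ second complex (K5 = 110 M⁻¹, k5 = 930 M⁻¹ s⁻¹)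
    second substrate + first product ⇌ idle adduct, settled at all times (K6 = 210 M⁻¹)

- what is said of first product includes idle adduct
- run time (elm): 40 h

- part of the starting material that has reacted at the end, elm
- part of the starting material that has reacted at the end, birch
- what raising the concentration of scavenger from its lowest to its highest value here does to the part of the starting material that has reacted (changes below 5 percentage points count as none) (it falls / no change / it rises)

Each enzyme molecule goes round one cycle, so the rate is c(free enzyme) as charged divided by a turnover time, and the rate is of first order in that small concentration. At steady state the turnover time is a sum: the two chemical steps cost 20.6 s, while binding costs 8.55 s for starting material and 8.89 s for second substrate at their charges, each growing as its own concentration falls. At the start that makes 38.1 s, or 0.472 mM h⁻¹. Starting material is the limiting reagent, since c(second substrate) is larger, and the two fall together at a fixed difference, so we can integrate the turnover time down to a residue of 0.333 mM. This gives the needed time 38.7 h, which is shorter than the run.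

Scavenger stands nowhere in this sum; it can act through the idle adduct, which holds second substrate. At the starting rate, birch keeps free first product near 0.109 mM, which would hold 0.253 mM as adduct, far less than the second substrate charged. We would therefore charge 12.0 mM of scavenger, keep the enzyme and the time, and expect about 96.7% reacted in both flasks.

The forecast gives 97.3% for elm and 97.2% for birch, with no change as the trend, holding that “doubling the scavenger barely changes conversion”. The simulation gives 97.2% for elm and 97.2% for birch, a difference of 0.086 percentage points, so the trend is no change.

Birch's residue of 0.285 mM at the end of the run lies below the 0.333 mM reckoned for 38.7 h. The neighbouring flask is birch with 0.0030 mM of free enzyme. Scaling by the charge, the reckoning gives that flask 64.5 h for that same residue, longer than its 40 h, so by this reckoning it stops short of that residue. The same sum taken to that flask's residue of 2.00 mM comes to 39.8 h, and that flask stands at 80.0% reacted after 40.0 h.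

The constants used here were drawn at random within sensible limits; what happens was integrated by code.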